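## Retrosynthetic overview

1. Target 27 ⇒ acetonide hydrolysis ⇐ allylic oxidation at C15 ⇐ 8‑O‑acylation of hydroxy lactone 19 with acetonide acid 23 (made from (R)‑solketal).
2. 19 ⇒ α‑methylenation of the saturated trans‑fused γ‑lactone 15.
3. Key disconnection C6–C7: 15 ⇒ acyclic aldehyde–enoate 13. The aldehyde carbon is used as a donor (samarium ketyl) toward the enoate β‑carbon; one step closes the cyclohexane, then the γ‑lactone, and sets C6 and C7.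
4. 13 ⇒ acid 11 ⇒ allyl ester 8 by an enantioselective boron‑enolate Ireland–Claisen rearrangement (C5–C10 bond; quaternary methyl/vinyl carbon and C5).
5. 8 ⇒ acid 7 + allylic alcohol 6 ⇒ vinylogous Mukaiyama aldol of dienol ether 2 with aldehyde 3 (C8–C9 bond, sets C8). Ring order: carbocycle first, lactone second; there is no other ring.

Atom labels follow elemanolide numbering: ring C5–C10; lactone O–C6, C7, C11(=C13), C12; ester on C8; C10 carries C14 (methyl) and C1=C2 (vinyl); C5 carries C4(=C3)–C15.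

Assumption: the sense of induction of the two chiral controllers (steps 2 and 6) is as drawn; if either is opposite, its enantiomer is used.

## Route

Step 1
Reactants: 1 3‑methylbut‑2‑enal
Product: 2 tert‑butyl(dimethyl){[(1E)‑3‑methylbuta‑1,3‑dien‑1‑yl]oxy}silane
Conditions: TBSOTf, Et3N, Et2O, 0 °C to rt
Reagents that add atoms: tert‑butyldimethylsilyl triflate, CC(C)(C)[Si](C)(C)OS(=O)(=O)C(F)(F)F
Why: O‑silylation of the enal with γ‑deprotonation by the amine gives the conjugated (E)‑dienol silyl ether (silyl dienol ether formation), the γ‑nucleophile for step 2.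

Step 2
Reactants: 2 tert‑butyl(dimethyl){[(1E)‑3‑methylbuta‑1,3‑dien‑1‑yl]oxy}silane; 3 ethyl (2E)‑4‑oxobut‑2‑enoate
Product: 4 ethyl (2E,4S,6E)‑4‑hydroxy‑6‑methyl‑8‑oxoocta‑2,6‑dienoate
Conditions: B‑phenyl‑oxazaborolidinone from N‑tosyl‑D‑tryptophan and PhBCl2 (0.5 equiv), i‑PrOH, EtCN, −78 °C
Reagents that add atoms: none
Why: Vinylogous Mukaiyama aldol reaction: the chiral boron Lewis acid binds the aldehyde oxygen of 3 and shields one face, so the γ‑carbon of 2 adds 1,2 to the open face, setting C8 (S) and re‑forming the (E)‑enal, while i‑PrOH takes up the silyl group.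

Step 3
Reactants: 4 ethyl (2E,4S,6E)‑4‑hydroxy‑6‑methyl‑8‑oxoocta‑2,6‑dienoate
Product: 5 ethyl (2E,4S,6E)‑4‑[(tert‑butyldimethylsilyl)oxy]‑6‑methyl‑8‑oxoocta‑2,6‑dienoate
Conditions: TBSCl, imidazole, DMF, 0 °C to rt
Reagents that add atoms: tert‑butyldimethylsilyl chloride, CC(C)(C)[Si](C)(C)Cl
Why: Silyl ether formation protects the C8 hydroxyl, and a γ‑silyloxy enoate (unlike a γ‑acyloxy one) is not reductively cleaved by SmI2 later.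

Step 4
Reactants: 5 ethyl (2E,4S,6E)‑4‑[(tert‑butyldimethylsilyl)oxy]‑6‑methyl‑8‑oxoocta‑2,6‑dienoate
Product: 6 ethyl (2E,4S,6E)‑4‑[(tert‑butyldimethylsilyl)oxy]‑8‑hydroxy‑6‑methylocta‑2,6‑dienoate
Conditions: NaBH4, CeCl3·7H2O, MeOH, −40 °C
Reagents that add atoms: none
Why: Luche reduction gives clean 1,2‑reduction of the enal to the (E)‑allylic alcohol and leaves the enoate ester untouched.

Step 5
Reactants: 6 ethyl (2E,4S,6E)‑4‑[(tert‑butyldimethylsilyl)oxy]‑8‑hydroxy‑6‑methylocta‑2,6‑dienoate; 7 3‑methylbut‑3‑enoic acid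
Product: 8 ethyl (2E,4S,6E)‑4‑[(tert‑butyldimethylsilyl)oxy]‑6‑methyl‑8‑[(3‑methylbut‑3‑enoyl)oxy]octa‑2,6‑dienoate
Conditions: DCC, DMAP (5 mol%), CH2Cl2, 0 °C
Reagents that add atoms: none
Why: Steglich esterification of the primary allylic alcohol at low temperature with catalytic DMAP keeps the β,γ‑unsaturated acyl group out of conjugation.

Step 6
Reactants: 8 ethyl (2E,4S,6E)‑4‑[(tert‑butyldimethylsilyl)oxy]‑6‑methyl‑8‑[(3‑methylbut‑3‑enoyl)oxy]octa‑2,6‑dienoate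
Product: 11 (2S,3S,5S,6E)‑5‑[(tert‑butyldimethylsilyl)oxy]‑3‑ethenyl‑8‑ethoxy‑3‑methyl‑8‑oxo‑2‑(prop‑1‑en‑2‑yl)oct‑6‑enoic acid, via boron dienolate 9 (not isolated), via acyloxyborane 10 (not isolated)
Conditions: (4R,5R)‑2‑bromo‑1,3‑bis{[3,5‑bis(trifluoromethyl)phenyl]sulfonyl}‑4,5‑diphenyl‑1,3,2‑diazaborolidine, Et3N, toluene–hexane, −78 °C to 4 °C; aqueous work‑up
Reagents that add atoms: none
Why: Enantioselective boron‑enolate Ireland–Claisen rearrangement: soft enolisation of the doubly activated CH2 gives the dienolate with the 2‑propenyl group trans to O–B; the chair [3,3] shift onto the (E)‑alkene fixes the C5/C10 relative configuration, and the chiral boron controller fixes its absolute sense (5S,10S), a reaction established on geranyl‑type esters for this elemane stereodiad.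

Step 7
Reactants: 11 (2S,3S,5S,6E)‑5‑[(tert‑butyldimethylsilyl)oxy]‑3‑ethenyl‑8‑ethoxy‑3‑methyl‑8‑oxo‑2‑(prop‑1‑en‑2‑yl)oct‑6‑enoic acid
Product: 13 ethyl (2E,4S,6S,7S)‑4‑[(tert‑butyldimethylsilyl)oxy]‑6‑ethenyl‑7‑formyl‑6,8‑dimethylnona‑2,8‑dienoate, via acid chloride 12 (not isolated)
Conditions: 1‑chloro‑N,N,2‑trimethylprop‑1‑en‑1‑amine (Ghosez's reagent), CH2Cl2, 0 °C; then LiAlH(Ot‑Bu)3, THF, −78 °C
Reagents that add atoms: none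
Why: Neutral acid chloride formation followed by partial hydride reduction stops at the hindered aldehyde without touching the enoate or epimerising C5; 13 is kept at or below 0 °C because it is a 1,5‑diene that could undergo Cope rearrangement to a conjugated enal on heating.

Step 8
Reactants: 13 ethyl (2E,4S,6S,7S)‑4‑[(tert‑butyldimethylsilyl)oxy]‑6‑ethenyl‑7‑formyl‑6,8‑dimethylnona‑2,8‑dienoate
Product: 15 (3aS,4S,6S,7S,7aR)‑4‑[(tert‑butyldimethylsilyl)oxy]‑6‑ethenyl‑6‑methyl‑7‑(prop‑1‑en‑2‑yl)hexahydro‑1‑benzofuran‑2(3H)‑one, via hydroxy ester 14 (not isolated)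
Conditions: SmI2 (2.5 equiv), MeOH (2 equiv), THF, −78 °C to 0 °C; then PPTS (cat.), toluene, 50 °C
Reagents that add atoms: none
Why: SmI2 ketyl–olefin (reductive aldehyde–enoate) cyclisation: one‑electron reduction turns the aldehyde carbon C6 into a nucleophilic ketyl that adds 6‑exo to the enoate β‑carbon C7, joining two carbons that are both acceptors; a chair transition state with the 2‑propenyl, OTBS, O–Sm and ester arm all equatorial (the axial C10 methyl disfavours an axial O–Sm) gives the 6,7‑trans hydroxy ester, which PPTS closes to the trans‑fused γ‑lactone.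

Step 9
Reactants: 15 (3aS,4S,6S,7S,7aR)‑4‑[(tert‑butyldimethylsilyl)oxy]‑6‑ethenyl‑6‑methyl‑7‑(prop‑1‑en‑2‑yl)hexahydro‑1‑benzofuran‑2(3H)‑one
Product: 18 (3aS,4S,6S,7S,7aR)‑4‑[(tert‑butyldimethylsilyl)oxy]‑6‑ethenyl‑6‑methyl‑3‑methylidene‑7‑(prop‑1‑en‑2‑yl)hexahydro‑1‑benzofuran‑2(3H)‑one, via Mannich base 16 (not isolated), via ammonium iodide 17 (not isolated)
Conditions: LDA, THF, −78 °C; CH2=NMe2+ I−, −78 °C to 0 °C; then MeI, MeOH, rt; then aq. NaHCO3, CH2Cl2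
Reagents that add atoms: Eschenmoser's salt (N,N‑dimethylmethyleneiminium iodide), C=[N+](C)C.[I-]
Why: α‑Methylenation by enolate Mannich reaction, N‑quaternisation and base‑induced elimination installs C13; C7 is β to the carbonyl and is not epimerised.

Step 10
Reactants: 18 (3aS,4S,6S,7S,7aR)‑4‑[(tert‑butyldimethylsilyl)oxy]‑6‑ethenyl‑6‑methyl‑3‑methylidene‑7‑(prop‑1‑en‑2‑yl)hexahydro‑1‑benzofuran‑2(3H)‑one
Product: 19 (3aR,4S,6S,7S,7aR)‑6‑ethenyl‑4‑hydroxy‑6‑methyl‑3‑methylidene‑7‑(prop‑1‑en‑2‑yl)hexahydro‑1‑benzofuran‑2(3H)‑one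
Conditions: HF·pyridine, pyridine, THF, 0 °C to rt
Reagents that add atoms: none
Why: Buffered fluoride desilylation frees the 8‑hydroxyl under mildly acidic conditions that avoid translactonisation and conjugate addition to the methylene lactone.

Step 11
Reactants: 20 [(4R)‑2,2‑dimethyl‑1,3‑dioxolan‑4‑yl]methanol
Product: 22 (4R)‑4‑ethynyl‑2,2‑dimethyl‑1,3‑dioxolane, via aldehyde 21 (not isolated)
Conditions: Dess–Martin periodinane, CH2Cl2, 0 °C to rt; then dimethyl (1‑diazo‑2‑oxopropyl)phosphonate, K2CO3, MeOH, 0 °C to rt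
Reagents that add atoms: dimethyl (1‑diazo‑2‑oxopropyl)phosphonate (Ohira–Bestmann reagent), CC(=O)C(=[N+]=[N-])P(=O)(OC)OC
Why: Alcohol oxidation and Ohira–Bestmann (Seyferth–Gilbert) homologation of the crude α‑alkoxy aldehyde give the terminal alkyne with the acetonide stereocentre intact.

Step 12
Reactants: 22 (4R)‑4‑ethynyl‑2,2‑dimethyl‑1,3‑dioxolane
Product: 23 2‑[(4R)‑2,2‑dimethyl‑1,3‑dioxolan‑4‑yl]prop‑2‑enoic acid
Conditions: Pd(OAc)2 (5 mol%), Xantphos, HCO2H, Ac2O (cat.), toluene, 80 °C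
Reagents that add atoms: formic acid, OC=O
Why: Palladium‑catalysed Markovnikov hydrocarboxylation of a terminal alkyne (formic acid as the CO and water source) puts the carboxyl on the internal carbon, giving the 2‑substituted acrylic acid directly.

Step 13
Reactants: 19 (3aR,4S,6S,7S,7aR)‑6‑ethenyl‑4‑hydroxy‑6‑methyl‑3‑methylidene‑7‑(prop‑1‑en‑2‑yl)hexahydro‑1‑benzofuran‑2(3H)‑one; 23 2‑[(4R)‑2,2‑dimethyl‑1,3‑dioxolan‑4‑yl]prop‑2‑enoic acid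
Product: 25 (3aR,4S,6S,7S,7aR)‑6‑ethenyl‑6‑methyl‑3‑methylidene‑2‑oxo‑7‑(prop‑1‑en‑2‑yl)octahydro‑1‑benzofuran‑4‑yl 2‑[(4R)‑2,2‑dimethyl‑1,3‑dioxolan‑4‑yl]prop‑2‑enoate, via mixed anhydride 24 (not isolated)
Conditions: 2,4,6‑trichlorobenzoyl chloride, Et3N, THF, rt; then 19, DMAP, toluene, rt
Reagents that add atoms: none
Why: Yamaguchi esterification acylates the equatorial secondary 8‑hydroxyl with retention, and the acetonide prevents the side‑chain diol from lactonising or competing.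

Step 14
Reactants: 25 (3aR,4S,6S,7S,7aR)‑6‑ethenyl‑6‑methyl‑3‑methylidene‑2‑oxo‑7‑(prop‑1‑en‑2‑yl)octahydro‑1‑benzofuran‑4‑yl 2‑[(4R)‑2,2‑dimethyl‑1,3‑dioxolan‑4‑yl]prop‑2‑enoate
Product: 26 (3aR,4S,6S,7R,7aR)‑6‑ethenyl‑7‑(3‑hydroxyprop‑1‑en‑2‑yl)‑6‑methyl‑3‑methylidene‑2‑oxooctahydro‑1‑benzofuran‑4‑yl 2‑[(4R)‑2,2‑dimethyl‑1,3‑dioxolan‑4‑yl]prop‑2‑enoate
Conditions: SeO2 (0.5 equiv), t‑BuOOH, CH2Cl2, 0 °C to rt
Reagents that add atoms: tert‑butyl hydroperoxide, CC(C)(C)OO; SeO2 (oxygen carrier), O=[Se]=O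
Why: SeO2 allylic oxidation (ene reaction then [2,3] shift) hydroxylates the methyl of the only electron‑rich alkene with allylic hydrogens, the 2‑propenyl group; the vinyl group has no allylic hydrogen and the two acrylate‑type alkenes are too electron‑poor.

Step 15
Reactants: 26 (3aR,4S,6S,7R,7aR)‑6‑ethenyl‑7‑(3‑hydroxyprop‑1‑en‑2‑yl)‑6‑methyl‑3‑methylidene‑2‑oxooctahydro‑1‑benzofuran‑4‑yl 2‑[(4R)‑2,2‑dimethyl‑1,3‑dioxolan‑4‑yl]prop‑2‑enoate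
Product: 27 (3aR,4S,6S,7R,7aR)‑6‑ethenyl‑7‑(3‑hydroxyprop‑1‑en‑2‑yl)‑6‑methyl‑3‑methylidene‑2‑oxooctahydro‑1‑benzofuran‑4‑yl (3R)‑3,4‑dihydroxy‑2‑methylidenebutanoate (CNP0234188.1)
Conditions: AcOH–H2O (4:1), rt to 40 °C
Reagents that add atoms: none
Why: Mild acid hydrolysis of the acetonide frees the diol under conditions too mild for γ‑lactonisation of the side chain or hydration of the alkenes.

## Compound list

1 | 3‑methylbut‑2‑enal | CC(C)=CC=O | starting material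
2 | tert‑butyl(dimethyl){[(1E)‑3‑methylbuta‑1,3‑dien‑1‑yl]oxy}silane | C=C(C)/C=C/O[Si](C)(C)C(C)(C)C | intermediate
3 | ethyl (2E)‑4‑oxobut‑2‑enoate | CCOC(=O)/C=C/C=O | starting material
4 | ethyl (2E,4S,6E)‑4‑hydroxy‑6‑methyl‑8‑oxoocta‑2,6‑dienoate | O=C/C=C(\C)C[C@H](O)/C=C/C(=O)OCC | intermediate
5 | ethyl (2E,4S,6E)‑4‑[(tert‑butyldimethylsilyl)oxy]‑6‑methyl‑8‑oxoocta‑2,6‑dienoate | O=C/C=C(\C)C[C@H](O[Si](C)(C)C(C)(C)C)/C=C/C(=O)OCC | intermediate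
6 | ethyl (2E,4S,6E)‑4‑[(tert‑butyldimethylsilyl)oxy]‑8‑hydroxy‑6‑methylocta‑2,6‑dienoate | OC/C=C(\C)C[C@H](O[Si](C)(C)C(C)(C)C)/C=C/C(=O)OCC | intermediate
7 | 3‑methylbut‑3‑enoic acid | C=C(C)CC(=O)O | starting material
8 | ethyl (2E,4S,6E)‑4‑[(tert‑butyldimethylsilyl)oxy]‑6‑methyl‑8‑[(3‑methylbut‑3‑enoyl)oxy]octa‑2,6‑dienoate | C=C(C)CC(=O)OC/C=C(\C)C[C@H](O[Si](C)(C)C(C)(C)C)/C=C/C(=O)OCC | intermediate
9 | boron dienolate of 8 (O‑boryl ketene acetal, 2‑propenyl trans to O–B, (4R,5R)‑diazaborolidine on boron) | C=C(C)/C=C(/OB1N(S(=O)(=O)c2cc(cc(c2)C(F)(F)F)C(F)(F)F)[C@H](c2ccccc2)[C@@H](c2ccccc2)N1S(=O)(=O)c1cc(cc(c1)C(F)(F)F)C(F)(F)F)OC/C=C(\C)C[C@H](O[Si](C)(C)C(C)(C)C)/C=C/C(=O)OCC | intermediate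
10 | acyloxyborane of acid 11 (B‑carboxylate of the (4R,5R)‑diazaborolidine) | C=C[C@](C)(C[C@H](O[Si](C)(C)C(C)(C)C)/C=C/C(=O)OCC)[C@@H](C(=O)OB1N(S(=O)(=O)c2cc(cc(c2)C(F)(F)F)C(F)(F)F)[C@H](c2ccccc2)[C@@H](c2ccccc2)N1S(=O)(=O)c1cc(cc(c1)C(F)(F)F)C(F)(F)F)C(C)=C | intermediate
11 | (2S,3S,5S,6E)‑5‑[(tert‑butyldimethylsilyl)oxy]‑3‑ethenyl‑8‑ethoxy‑3‑methyl‑8‑oxo‑2‑(prop‑1‑en‑2‑yl)oct‑6‑enoic acid | C=C[C@](C)(C[C@H](O[Si](C)(C)C(C)(C)C)/C=C/C(=O)OCC)[C@@H](C(=O)O)C(C)=C | intermediate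
12 | ethyl (2E,4S,6S,7S)‑4‑[(tert‑butyldimethylsilyl)oxy]‑7‑(chlorocarbonyl)‑6‑ethenyl‑6,8‑dimethylnona‑2,8‑dienoate | C=C[C@](C)(C[C@H](O[Si](C)(C)C(C)(C)C)/C=C/C(=O)OCC)[C@@H](C(=O)Cl)C(C)=C | intermediate
13 | ethyl (2E,4S,6S,7S)‑4‑[(tert‑butyldimethylsilyl)oxy]‑6‑ethenyl‑7‑formyl‑6,8‑dimethylnona‑2,8‑dienoate | C=C[C@](C)(C[C@H](O[Si](C)(C)C(C)(C)C)/C=C/C(=O)OCC)[C@@H](C=O)C(C)=C | intermediate
14 | ethyl 2‑[(1S,2R,3S,4S,6S)‑6‑[(tert‑butyldimethylsilyl)oxy]‑4‑ethenyl‑2‑hydroxy‑4‑methyl‑3‑(prop‑1‑en‑2‑yl)cyclohexyl]acetate | C=C[C@]1(C)C[C@H](O[Si](C)(C)C(C)(C)C)[C@@H](CC(=O)OCC)[C@H](O)[C@H]1C(C)=C | intermediate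
15 | (3aS,4S,6S,7S,7aR)‑4‑[(tert‑butyldimethylsilyl)oxy]‑6‑ethenyl‑6‑methyl‑7‑(prop‑1‑en‑2‑yl)hexahydro‑1‑benzofuran‑2(3H)‑one | C=C[C@]1(C)C[C@H](O[Si](C)(C)C(C)(C)C)[C@H]2CC(=O)O[C@@H]2[C@H]1C(C)=C | intermediate
16 | 3‑[(dimethylamino)methyl] derivative of 15 (C3 epimers) | C=C[C@]1(C)C[C@H](O[Si](C)(C)C(C)(C)C)[C@H]2C(CN(C)C)C(=O)O[C@@H]2[C@H]1C(C)=C | intermediate
17 | 3‑[(trimethylammonio)methyl] derivative of 15, iodide (C3 epimers) | C=C[C@]1(C)C[C@H](O[Si](C)(C)C(C)(C)C)[C@H]2C(C[N+](C)(C)C)C(=O)O[C@@H]2[C@H]1C(C)=C.[I-] | intermediate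
18 | (3aS,4S,6S,7S,7aR)‑4‑[(tert‑butyldimethylsilyl)oxy]‑6‑ethenyl‑6‑methyl‑3‑methylidene‑7‑(prop‑1‑en‑2‑yl)hexahydro‑1‑benzofuran‑2(3H)‑one | C=C[C@]1(C)C[C@H](O[Si](C)(C)C(C)(C)C)[C@H]2C(=C)C(=O)O[C@@H]2[C@H]1C(C)=C | intermediate
19 | (3aR,4S,6S,7S,7aR)‑6‑ethenyl‑4‑hydroxy‑6‑methyl‑3‑methylidene‑7‑(prop‑1‑en‑2‑yl)hexahydro‑1‑benzofuran‑2(3H)‑one | C=C[C@]1(C)C[C@H](O)[C@H]2C(=C)C(=O)O[C@@H]2[C@H]1C(C)=C | intermediate
20 | [(4R)‑2,2‑dimethyl‑1,3‑dioxolan‑4‑yl]methanol ((R)‑solketal) | OC[C@@H]1COC(C)(C)O1 | starting material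
21 | (4S)‑2,2‑dimethyl‑1,3‑dioxolane‑4‑carbaldehyde | O=C[C@@H]1COC(C)(C)O1 | intermediate
22 | (4R)‑4‑ethynyl‑2,2‑dimethyl‑1,3‑dioxolane | C#C[C@@H]1COC(C)(C)O1 | intermediate
23 | 2‑[(4R)‑2,2‑dimethyl‑1,3‑dioxolan‑4‑yl]prop‑2‑enoic acid | OC(=O)C(=C)[C@@H]1COC(C)(C)O1 | intermediate
24 | 2‑[(4R)‑2,2‑dimethyl‑1,3‑dioxolan‑4‑yl]prop‑2‑enoic 2,4,6‑trichlorobenzoic anhydride | C=C(C(=O)OC(=O)c1c(Cl)cc(Cl)cc1Cl)[C@@H]1COC(C)(C)O1 | intermediate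
25 | (3aR,4S,6S,7S,7aR)‑6‑ethenyl‑6‑methyl‑3‑methylidene‑2‑oxo‑7‑(prop‑1‑en‑2‑yl)octahydro‑1‑benzofuran‑4‑yl 2‑[(4R)‑2,2‑dimethyl‑1,3‑dioxolan‑4‑yl]prop‑2‑enoate | C=C[C@]1(C)C[C@H](OC(=O)C(=C)[C@@H]3COC(C)(C)O3)[C@H]2C(=C)C(=O)O[C@@H]2[C@H]1C(C)=C | intermediate
26 | (3aR,4S,6S,7R,7aR)‑6‑ethenyl‑7‑(3‑hydroxyprop‑1‑en‑2‑yl)‑6‑methyl‑3‑methylidene‑2‑oxooctahydro‑1‑benzofuran‑4‑yl 2‑[(4R)‑2,2‑dimethyl‑1,3‑dioxolan‑4‑yl]prop‑2‑enoate | C=C[C@]1(C)C[C@H](OC(=O)C(=C)[C@@H]3COC(C)(C)O3)[C@H]2C(=C)C(=O)O[C@@H]2[C@H]1C(=C)CO | intermediate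
27 | (3aR,4S,6S,7R,7aR)‑6‑ethenyl‑7‑(3‑hydroxyprop‑1‑en‑2‑yl)‑6‑methyl‑3‑methylidene‑2‑oxooctahydro‑1‑benzofuran‑4‑yl (3R)‑3,4‑dihydroxy‑2‑methylidenebutanoate | C=C[C@]1(C)C[C@H](OC(=O)C(=C)[C@@H](O)CO)[C@H]2C(=C)C(=O)O[C@@H]2[C@H]1C(=C)CO | target

## Step count and risks

Total: 15 steps. Longest linear sequence: 13 steps (steps 1–10, then 13–15); the side‑chain acid takes 2 steps (11–12).

**Step 2 (vinylogous aldol).** Dienol ether 2 is also a diene and 3 a good dienophile, so Diels–Alder or 1,4‑addition may compete, and the enantioselectivity on this aldehyde is untested. The fallback sets out from 3 and returns at 5. 3‑Methylbut‑2‑enoyl chloride and morpholine give 4‑(3‑methylbut‑2‑enoyl)morpholine F1. LDA and TBSCl convert it into the N,O‑silyl ketene acetal 4‑{(1Z)‑1‑[(tert‑butyldimethylsilyl)oxy]‑3‑methylbuta‑1,3‑dien‑1‑yl}morpholine F2. SiCl4 with a chiral bisphosphoramide (Lewis‑base‑activated Lewis acid catalysis, which adds 1,2 to enals) joins F2 to 3 at the γ‑carbon to give ethyl (2E,4S,6E)‑4‑hydroxy‑6‑methyl‑8‑(morpholin‑4‑yl)‑8‑oxoocta‑2,6‑dienoate F3. Silylation gives ethyl (2E,4S,6E)‑4‑[(tert‑butyldimethylsilyl)oxy]‑6‑methyl‑8‑(morpholin‑4‑yl)‑8‑oxoocta‑2,6‑dienoate F4. Cp2Zr(H)Cl then reduces the tertiary amide to the aldehyde in the presence of the ester, giving 5.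

**Step 8 (samarium ketyl cyclisation).** Pinacol coupling, simple aldehyde reduction or the wrong C6/C7 diastereomer are possible. The fallback sets out from 13 and returns at 14, making the same C6–C7 bond with an acyl anion instead of a ketyl. An N‑mesityl triazolium‑derived carbene converts the aldehyde into a Breslow intermediate that adds 6‑exo to the enoate (intramolecular Stetter reaction). This gives ethyl 2‑[(1R,3S,4S,6S)‑6‑[(tert‑butyldimethylsilyl)oxy]‑4‑ethenyl‑4‑methyl‑2‑oxo‑3‑(prop‑1‑en‑2‑yl)cyclohexyl]acetate F5, in which C5 and C7 are both α to the ketone and settle in the all‑equatorial arrangement. Reduction under thermodynamic control (SmI2, i‑PrOH, THF) gives the equatorial alcohol 14, which is lactonised to 15 as in the second stage of step 8.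

**Step 14 (allylic oxidation).** Over‑oxidation to the enal or low conversion on this dense substrate is likely. The fallback sets out from 25 and returns at 27. Ene‑type chlorination with hypochlorous acid (Ca(OCl)2, CO2, CH2Cl2–H2O, 0 °C) gives (3aR,4S,6S,7R,7aR)‑7‑(3‑chloroprop‑1‑en‑2‑yl)‑6‑ethenyl‑6‑methyl‑3‑methylidene‑2‑oxooctahydro‑1‑benzofuran‑4‑yl 2‑[(4R)‑2,2‑dimethyl‑1,3‑dioxolan‑4‑yl]prop‑2‑enoate F6. Displacement with HCO2Na in DMF gives the corresponding 7‑[3‑(formyloxy)prop‑1‑en‑2‑yl] ester F7. The aqueous acetic acid of step 15 then cleaves both the formate and the acetonide to give 27.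

## Further compounds

F1 | step 2 | 4‑(3‑methylbut‑2‑enoyl)morpholine | CC(C)=CC(=O)N1CCOCC1
F2 | step 2 | 4‑{(1Z)‑1‑[(tert‑butyldimethylsilyl)oxy]‑3‑methylbuta‑1,3‑dien‑1‑yl}morpholine | C=C(C)/C=C(\O[Si](C)(C)C(C)(C)C)N1CCOCC1
F3 | step 2 | ethyl (2E,4S,6E)‑4‑hydroxy‑6‑methyl‑8‑(morpholin‑4‑yl)‑8‑oxoocta‑2,6‑dienoate | O=C(/C=C(\C)C[C@H](O)/C=C/C(=O)OCC)N1CCOCC1
F4 | step 2 | ethyl (2E,4S,6E)‑4‑[(tert‑butyldimethylsilyl)oxy]‑6‑methyl‑8‑(morpholin‑4‑yl)‑8‑oxoocta‑2,6‑dienoate | O=C(/C=C(\C)C[C@H](O[Si](C)(C)C(C)(C)C)/C=C/C(=O)OCC)N1CCOCC1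
F5 | step 8 | ethyl 2‑[(1R,3S,4S,6S)‑6‑[(tert‑butyldimethylsilyl)oxy]‑4‑ethenyl‑4‑methyl‑2‑oxo‑3‑(prop‑1‑en‑2‑yl)cyclohexyl]acetate | C=C[C@]1(C)C[C@H](O[Si](C)(C)C(C)(C)C)[C@@H](CC(=O)OCC)C(=O)[C@H]1C(C)=C
F6 | step 14 | (3aR,4S,6S,7R,7aR)‑7‑(3‑chloroprop‑1‑en‑2‑yl)‑6‑ethenyl‑6‑methyl‑3‑methylidene‑2‑oxooctahydro‑1‑benzofuran‑4‑yl 2‑[(4R)‑2,2‑dimethyl‑1,3‑dioxolan‑4‑yl]prop‑2‑enoate | C=C[C@]1(C)C[C@H](OC(=O)C(=C)[C@@H]3COC(C)(C)O3)[C@H]2C(=C)C(=O)O[C@@H]2[C@H]1C(=C)CCl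
F7 | step 14 | (3aR,4S,6S,7R,7aR)‑6‑ethenyl‑7‑[3‑(formyloxy)prop‑1‑en‑2‑yl]‑6‑methyl‑3‑methylidene‑2‑oxooctahydro‑1‑benzofuran‑4‑yl 2‑[(4R)‑2,2‑dimethyl‑1,3‑dioxolan‑4‑yl]prop‑2‑enoate | C=C[C@]1(C)C[C@H](OC(=O)C(=C)[C@@H]3COC(C)(C)O3)[C@H]2C(=C)C(=O)O[C@@H]2[C@H]1C(=C)COC=O
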